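**Assumption:** (R)-but-3-yn-2-ol (≥98% ee) and methyl 3-oxohept-6-enoate are bought as catalogue compounds.

**Retrosynthetic overview**
- The target is opened to a 1,4-cyclohexadiene mixed ketal that aromatises by loss of Me3SiOH.
- That ketal comes from one intramolecular [4+2] cycloaddition of an ester-derived 1-alkoxy-1,3-bis(silyloxy)diene onto a tethered terminal alkyne (bonds C7a–C3a and C5–C4). The carbocycle and the O-heterocycle form together in this single operation, which is the last step.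
- The diene comes from the β-keto ester of a homopropargylic alcohol: the ester oxygen becomes the ring oxygen, and the keto ester supplies C7a, C7, C6(OH), C5 and the allyl group.
- The β-keto ester comes from the anti alcohol and methyl 3-oxohept-6-enoate.
- The alcohol, carrying both stereocentres, comes from 3,4,5-trimethoxybenzaldehyde and a chiral allenylindium made from (R)-but-3-yn-2-yl mesylate. The trimethoxyphenyl ring is bought.

**Route**

Step 1
Reactants: 1 (R)-but-3-yn-2-ol
Product: 2 (R)-but-3-yn-2-yl methanesulfonate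
Conditions: MsCl, Et3N, CH2Cl2, −78 → 0 °C
Reagents that add atoms: methanesulfonyl chloride, CS(=O)(=O)Cl
Why: O-sulfonylation of the alcohol; the C–O bond of the stereocentre is not touched, so the R configuration is retained.

Step 2
Reactants: 2 (R)-but-3-yn-2-yl methanesulfonate; 3 3,4,5-trimethoxybenzaldehyde
Product: 5 (1S,2S)-2-methyl-1-(3,4,5-trimethoxyphenyl)but-3-yn-1-ol, via allenylindium 4 (not isolated)
Conditions: Pd(dppf)Cl2 (5 mol %), InI (indium monoiodide, 1.5 equiv), THF–HMPA 3:1, rt; aq. NH4Cl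
Reagents that add atoms: none
Why: Marshall propargylation: zerovalent palladium (formed from Pd(dppf)Cl2) adds anti-SN2′ to the (R)-mesylate, transmetalation to indium with retention gives the (aS)-allenylindium 4, and 4 adds to the aldehyde through a closed six-membered SE2′ transition state with the aryl group away from the allenyl methyl, so the methyl-bearing carbon becomes S (net inversion of the mesylate centre) and the carbinol S (anti).

Step 3
Reactants: 5 (1S,2S)-2-methyl-1-(3,4,5-trimethoxyphenyl)but-3-yn-1-ol; 6 methyl 3-oxohept-6-enoate (1.5 equiv)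
Product: 7 (1S,2S)-2-methyl-1-(3,4,5-trimethoxyphenyl)but-3-yn-1-yl 3-oxohept-6-enoate
Conditions: DMAP (0.3 equiv), PhMe, reflux, 4 Å sieves (MeOH removal)
Reagents that add atoms: none
Why: DMAP-catalysed transesterification of a β-keto ester, driven by removal of methanol; no bond to either stereocentre is made or broken.

Step 4
Reactants: 7 (1S,2S)-2-methyl-1-(3,4,5-trimethoxyphenyl)but-3-yn-1-yl 3-oxohept-6-enoate
Product: 11 (2S,3S)-5-allyl-3-methyl-2-(3,4,5-trimethoxyphenyl)-2,3-dihydro-1-benzofuran-6-ol, via bis-silyl diene 8 (not isolated), via cycloadduct 9 (not isolated), via aryl silyl ether 10 (not isolated)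
Conditions: TMSOTf (2.4 equiv), Et3N (3.5 equiv), PhMe, 0 °C → rt; supernatant heated at 150 °C (sealed tube, 0.01 M); then TFA, CH2Cl2, 0 °C → rt
Reagents that add atoms: trimethylsilyl trifluoromethanesulfonate, C[Si](C)(C)OS(=O)(=O)C(F)(F)F (its silyl groups sit in 8, 9 and 10 and are gone in 11)
Why: Proposed new method: soft bis-enolisation (TMSOTf/Et3N, as used for Chan-type 1-alkoxy-1,3-bis(silyloxy)dienes) turns the keto ester into diene 8, whose ketene-acetal oxygen holds the alkyne on a three-atom tether. A thermal intramolecular Diels–Alder reaction (diene C1 to the internal alkyne carbon, diene C4 to the terminal one) then builds the carbocycle and the oxolane ring together. The closest known reaction types are the thermal cycloaddition of 2-amino- and 2-alkoxyfurans onto heteroatom-tethered unactivated alkynes and the benzannulation of Chan/Brassard dienes with alkynes. 1,4-Loss of Me3SiOH from the mixed ketal 9 aromatises the ring to 10, and acid cleaves the aryl silyl ether. Both stereocentres come unchanged from 5, and the acid finish also re-closes any ring-opened benzylic alcohol to the more stable 2,3-trans ring.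

**Compound list**
1 | (R)-but-3-yn-2-ol | C[C@H](C#C)O | starting material
2 | (R)-but-3-yn-2-yl methanesulfonate | C[C@H](C#C)OS(C)(=O)=O | intermediate
3 | 3,4,5-trimethoxybenzaldehyde | COc1cc(C=O)cc(OC)c1OC | starting material
4 | (aS)-buta-1,2-dien-1-yl(iodo)indium methanesulfonate | CC([H])=[C@@]=C([H])[In](I)OS(C)(=O)=O | intermediate (not isolated)
5 | (1S,2S)-2-methyl-1-(3,4,5-trimethoxyphenyl)but-3-yn-1-ol | O[C@H](c1cc(OC)c(OC)c(OC)c1)[C@H](C#C)C | intermediate
6 | methyl 3-oxohept-6-enoate | COC(=O)CC(=O)CCC=C | starting material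
7 | (1S,2S)-2-methyl-1-(3,4,5-trimethoxyphenyl)but-3-yn-1-yl 3-oxohept-6-enoate | C=CCCC(=O)CC(=O)O[C@H](c1cc(OC)c(OC)c(OC)c1)[C@H](C#C)C | intermediate
8 | (1Z,3Z)-1-{[(1S,2S)-2-methyl-1-(3,4,5-trimethoxyphenyl)but-3-yn-1-yl]oxy}-1,3-bis(trimethylsilyloxy)hepta-1,3,6-triene | C=CC/C=C(\O[Si](C)(C)C)/C=C(\O[Si](C)(C)C)/O[C@H](c1cc(OC)c(OC)c(OC)c1)[C@H](C#C)C | intermediate (not isolated)
9 | (2S,3S)-5-allyl-3-methyl-6,7a-bis(trimethylsilyloxy)-2-(3,4,5-trimethoxyphenyl)-2,3,5,7a-tetrahydro-1-benzofuran (C5/C7a epimers unassigned; both aromatise to 10) | C=CCC1C=C2C(C=C1O[Si](C)(C)C)(O[Si](C)(C)C)O[C@H](c1cc(OC)c(OC)c(OC)c1)[C@H]2C | intermediate (not isolated)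
10 | (2S,3S)-5-allyl-3-methyl-6-(trimethylsilyloxy)-2-(3,4,5-trimethoxyphenyl)-2,3-dihydro-1-benzofuran | C=CCc1cc2c(cc1O[Si](C)(C)C)O[C@H](c1cc(OC)c(OC)c(OC)c1)[C@H]2C | intermediate (not isolated)
11 | (2S,3S)-5-allyl-3-methyl-2-(3,4,5-trimethoxyphenyl)-2,3-dihydro-1-benzofuran-6-ol (CNP0286233.1) | C=CCc1cc2c(cc1O)O[C@H](c1cc(OC)c(OC)c(OC)c1)[C@H]2C | target

**Step count:** 4 steps in total. Longest linear sequence: 4 steps (1 → 2 → 5 → 7 → 11).

**Steps most likely to fail, with fallbacks**

Step 4. The cycloaddition is untested. Only the (1Z)-ketene acetal, with the tether oxygen on the outside of the diene, can reach the transition state, and the unactivated alkyne may react more slowly than 8 decomposes. The fallback sets out from 7 and returns at 10; it replaces the alkyne by a LUMO-lowered alkene that loses its activating group on aromatisation. Markovnikov hydrothiolation of 7 (4-methylbenzenethiol, Pd(OAc)2 cat., THF, 40 °C) gives (1S,2R)-2-methyl-3-[(4-methylphenyl)sulfanyl]-1-(3,4,5-trimethoxyphenyl)but-3-en-1-yl 3-oxohept-6-enoate F1. Oxidation (m-CPBA, 2.1 equiv, CH2Cl2, −20 → 0 °C) gives (1S,2R)-2-methyl-3-[(4-methylphenyl)sulfonyl]-1-(3,4,5-trimethoxyphenyl)but-3-en-1-yl 3-oxohept-6-enoate F2. TMSOTf/Et3N then gives the (1Z,3Z)-1-alkoxy-1,3-bis(trimethylsilyloxy)hepta-1,3,6-triene F3. Its nucleophilic diene terminus now meets the CH2 end of a 1,1-disubstituted vinyl sulfone, which is the electronically matched orientation, so cyclisation to the (2S,3R)-3a-sulfonyl-2,3,3a,4,5,7a-hexahydro-1-benzofuran F4 should run at 25–80 °C. Warming and then DBU expel Me3SiOH and 4-methylbenzenesulfinic acid, driven by aromatisation, to give 10, which is desilylated to 11 as in step 4.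

Step 2. Aromatic aldehydes give lower anti:syn ratios than aliphatic ones with allenylindium reagents, and any loss of ee in 4 is carried through. The fallback sets out from 3 and returns at 5; it uses catalytic enantioselective reductive coupling instead of chirality transfer from the mesylate. Aldehyde 3 and but-3-en-1-yn-1-yl(triisopropyl)silane are coupled with the cyclometalated iridium catalyst made from [Ir(cod)Cl]2, a SEGPHOS-type bisphosphine (the antipode that gives the 1S,2S series) and 4-cyano-3-nitrobenzoic acid, with HCO2H as reductant. The enyne acts as an anti-selective allenyl-iridium equivalent and gives (1S,2S)-2-methyl-4-(triisopropylsilyl)-1-(3,4,5-trimethoxyphenyl)but-3-yn-1-ol F5. TBAF in THF removes the silyl group to give 5.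

Step 3. Acyl transfer to a hindered, ionisable benzylic alcohol is slow and reversible. The fallback sets out from 5 and returns at 7; it builds the keto ester on the alcohol by C–C bond formation (Blaise reaction). Bromoacetyl bromide and pyridine in CH2Cl2 at 0 °C give (1S,2S)-2-methyl-1-(3,4,5-trimethoxyphenyl)but-3-yn-1-yl 2-bromoacetate F6. Activated zinc dust and pent-4-enenitrile in refluxing THF, followed by aqueous K2CO3, give (1S,2S)-2-methyl-1-(3,4,5-trimethoxyphenyl)but-3-yn-1-yl (2Z)-3-aminohepta-2,6-dienoate F7. 1 M HCl in THF hydrolyses F7 to 7.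

**Further compounds**
F1 | step 4 | (1S,2R)-2-methyl-3-[(4-methylphenyl)sulfanyl]-1-(3,4,5-trimethoxyphenyl)but-3-en-1-yl 3-oxohept-6-enoate | C=CCCC(=O)CC(=O)O[C@H](c1cc(OC)c(OC)c(OC)c1)[C@H](C(=C)Sc1ccc(C)cc1)C
F2 | step 4 | (1S,2R)-2-methyl-3-[(4-methylphenyl)sulfonyl]-1-(3,4,5-trimethoxyphenyl)but-3-en-1-yl 3-oxohept-6-enoate | C=CCCC(=O)CC(=O)O[C@H](c1cc(OC)c(OC)c(OC)c1)[C@H](C(=C)S(=O)(=O)c1ccc(C)cc1)C
F3 | step 4 | (1Z,3Z)-1-{[(1S,2R)-2-methyl-3-[(4-methylphenyl)sulfonyl]-1-(3,4,5-trimethoxyphenyl)but-3-en-1-yl]oxy}-1,3-bis(trimethylsilyloxy)hepta-1,3,6-triene | C=CC/C=C(\O[Si](C)(C)C)/C=C(\O[Si](C)(C)C)/O[C@H](c1cc(OC)c(OC)c(OC)c1)[C@H](C(=C)S(=O)(=O)c1ccc(C)cc1)C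
F4 | step 4 | (2S,3R)-5-allyl-3-methyl-3a-[(4-methylphenyl)sulfonyl]-6,7a-bis(trimethylsilyloxy)-2-(3,4,5-trimethoxyphenyl)-2,3,3a,4,5,7a-hexahydro-1-benzofuran (C3a/C5/C7a unassigned) | C=CCC1CC2(S(=O)(=O)c3ccc(C)cc3)C(C=C1O[Si](C)(C)C)(O[Si](C)(C)C)O[C@H](c1cc(OC)c(OC)c(OC)c1)[C@H]2C
F5 | step 2 | (1S,2S)-2-methyl-4-(triisopropylsilyl)-1-(3,4,5-trimethoxyphenyl)but-3-yn-1-ol | O[C@H](c1cc(OC)c(OC)c(OC)c1)[C@H](C#C[Si](C(C)C)(C(C)C)C(C)C)C
F6 | step 3 | (1S,2S)-2-methyl-1-(3,4,5-trimethoxyphenyl)but-3-yn-1-yl 2-bromoacetate | BrCC(=O)O[C@H](c1cc(OC)c(OC)c(OC)c1)[C@H](C#C)C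
F7 | step 3 | (1S,2S)-2-methyl-1-(3,4,5-trimethoxyphenyl)but-3-yn-1-yl (2Z)-3-aminohepta-2,6-dienoate | C=CCC/C(N)=C/C(=O)O[C@H](c1cc(OC)c(OC)c(OC)c1)[C@H](C#C)C
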